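The strategy cuts the methoxyquinone (ring A: C1=O, C2–OMe, C3–H, C4=O, C5–OAr, C6–CH2) away from the edge C5=C6 that it shares with the 18-membered ring. That edge is the retron of an oxygen-polarised alkyne. The precursor is therefore macrocyclic aryl ynol ether 14, which already holds rings B, C and D. One photochemical operation with diazoketone 18 (Wolff rearrangement, [2+2] cycloaddition, 4π opening, 6π closure: Danheiser benzannulation) forges C4–C5 and C1–C2, together with C1–C6 and C3–C4. It delivers a guaiacol-type phenol whose free para carbon C4 is then oxidised to the quinone.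

Key step: step 10

Remark: ring B is the para-phenylene, ring C the trisubstituted ring that ends as the free phenol, and ring D the meta-phenylene. The target has no stereocentre. The alkene geometry of 6 and 8 is left open because both isomers converge in step 5.

Step 1
Reactants: 1 3-bromo-4-hydroxybenzaldehyde
Product: 2 3-bromo-4-(methoxymethoxy)benzaldehyde
Conditions: MOMCl, iPr2NEt, CH2Cl2, 0 °C to rt
Reagents that add atoms: chloromethyl methyl ether, COCCl
Why: Williamson-type O-alkylation of the acidic phenol gives an acetal protecting group that tolerates every basic, reductive and photochemical step ahead and leaves under mild acid at the end.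

Step 2
Reactants: 3 [3-(benzyloxy)phenyl]methanol
Product: 4 [3-(benzyloxy)benzyl]triphenylphosphonium bromide
Conditions: PPh3·HBr, MeCN, reflux
Reagents that add atoms: triphenylphosphine hydrobromide, [Br-].[PH+](c1ccccc1)(c1ccccc1)c1ccccc1
Why: Acid-promoted nucleophilic substitution of the benzylic alcohol by PPh3 (phosphonium salt formation) needs no separate halide and leaves the benzyl aryl ether untouched.

Step 3
Reactants: 2 3-bromo-4-(methoxymethoxy)benzaldehyde; 4 [3-(benzyloxy)benzyl]triphenylphosphonium bromide
Product: 6 3'-(benzyloxy)-3-bromo-4-(methoxymethoxy)stilbene (E/Z mixture), via phosphonium ylide 5 (not isolated)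
Conditions: KOtBu, THF, 0 °C; then 2, 0 °C to rt
Reagents that add atoms: none
Why: Wittig olefination of the aldehyde by the semi-stabilised benzylic ylide 5 joins rings C and D, and the E/Z mixture is of no consequence because step 5 saturates the alkene.

Step 4
Reactants: 6 3'-(benzyloxy)-3-bromo-4-(methoxymethoxy)stilbene; 7 methyl 3-(4-hydroxyphenyl)propanoate
Product: 8 methyl 3-(4-{5-[3-(benzyloxy)styryl]-2-(methoxymethoxy)phenoxy}phenyl)propanoate (E/Z mixture)
Conditions: CuI (10 mol%), picolinic acid (20 mol%), K3PO4, DMSO, 90 °C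
Reagents that add atoms: none
Why: Ullmann-type copper-catalysed diaryl ether coupling, in which the picolinate ligand is suited to ortho-alkoxy aryl bromides and the conditions spare the methyl ester and the acetal.

Step 5
Reactants: 8 methyl 3-(4-{5-[3-(benzyloxy)styryl]-2-(methoxymethoxy)phenoxy}phenyl)propanoate
Product: 9 methyl 3-(4-{5-[2-(3-hydroxyphenyl)ethyl]-2-(methoxymethoxy)phenoxy}phenyl)propanoate
Conditions: H2 (1 atm), 10% Pd/C, EtOAc, rt
Reagents that add atoms: none
Why: Heterogeneous catalytic hydrogenation saturates the stilbene and hydrogenolyses the benzyl ether in the same flask, while ester, diaryl ether and MOM acetal are inert under neutral conditions.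

Step 6
Reactants: 9 methyl 3-(4-{5-[2-(3-hydroxyphenyl)ethyl]-2-(methoxymethoxy)phenoxy}phenyl)propanoate
Product: 10 1-chloro-4-(4-{5-[2-(3-hydroxyphenyl)ethyl]-2-(methoxymethoxy)phenoxy}phenyl)butan-2-one
Conditions: ICH2Cl, MeLi·LiBr (excess, added last), THF, −78 °C; AcOH/THF quench at −78 °C
Reagents that add atoms: chloroiodomethane, ClCI
Why: Carbenoid homologation of an ester, in which iodine–lithium exchange gives chloromethyllithium in the presence of the substrate, it adds once to the ester carbonyl at −78 °C and the cold acidic quench releases the α-chloroketone, the phenol being merely carried as its lithium salt.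

Step 7
Reactants: 10 1-chloro-4-(4-{5-[2-(3-hydroxyphenyl)ethyl]-2-(methoxymethoxy)phenoxy}phenyl)butan-2-one
Product: 11 18-membered macrocyclic α-aryloxy ketone (ring D–O–CH2–C(=O)–CH2CH2–ring B)
Conditions: Cs2CO3, MeCN, 60 °C, slow addition of 10 (final about 2 mM)
Reagents that add atoms: none
Why: Intramolecular Williamson ether synthesis (SN2 of the caesium phenoxide on the highly reactive α-chloroketone) under pseudo-high dilution closes the 18-membered ring, the only nucleophile in the molecule being the ring D phenoxide.

Step 8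
Reactants: 11 18-membered macrocyclic α-aryloxy ketone
Product: 14 18-membered macrocyclic aryl ynol ether (ring D–O–C≡C–CH2CH2–ring B), via lithium (Z)-enolate 12 (not isolated), via (Z)-enol triflate 13 (not isolated)
Conditions: LiN(SiMe3)2, THF/DMPU, −78 °C; PhNTf2, −78 °C to rt; then KOtBu, THF, −78 to −20 °C
Reagents that add atoms: lithium hexamethyldisilazide, [Li+].C[Si](C)(C)[N-][Si](C)(C)C (lithium of 12 only); N-phenylbis(trifluoromethanesulfonimide), O=S(=O)(N(c1ccccc1)S(=O)(=O)C(F)(F)F)C(F)(F)F (triflyl group of 13 only)
Why: Known two-stage route from α-alkoxy ketones to ynol ethers, in which the more acidic OCH2 site gives the chelated (Z)-enolate 12, O-triflation fixes H and OTf anti in 13 and an E2 anti elimination with KOtBu releases the triple bond.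

Step 9
Reactants: 15 (E)-4-methoxybut-3-en-2-one
Product: 18 (E)-1-diazo-4-methoxybut-3-en-2-one, via lithium dienolate 16 (not isolated), via trifluoroacetyl diketone 17 (not isolated)
Conditions: LiN(SiMe3)2, THF, −78 °C; CF3CO2CH2CF3; then MsN3, Et3N, H2O, MeCN, rt
Reagents that add atoms: lithium hexamethyldisilazide, [Li+].C[Si](C)(C)[N-][Si](C)(C)C (lithium of 16 only); 2,2,2-trifluoroethyl trifluoroacetate, O=C(OCC(F)(F)F)C(F)(F)F (trifluoroacetyl group of 17 only); methanesulfonyl azide, CS(=O)(=O)N=[N+]=[N-]
Why: Deacylative Regitz diazo transfer, in which kinetic trifluoroacetylation of the methyl group activates it for diazo transfer from MsN3 and the trifluoroacetyl group leaves with the sulfonamide, so that no diazoalkane ever meets the enone.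

Step 10
Reactants: 14 18-membered macrocyclic aryl ynol ether; 18 (E)-1-diazo-4-methoxybut-3-en-2-one
Product: 23 macrocyclic guaiacol-type phenol (ring A as 2-methoxy-5-aryloxy-6-alkylphenol with C3–H and C4–H), via vinylketene 19 (not isolated), via vinylcyclobutenone 20 (not isolated), via dienylketene 21 (not isolated), via cyclohexadienone 22 (not isolated)
Conditions: hν (300 nm, Pyrex), ClCH2CH2Cl, rt, 18 added in portions (excess); then 80 °C
Reagents that add atoms: none
Why: Light expels N2 from 18 and the methoxyvinyl group migrates (photochemical Wolff rearrangement) to give vinylketene 19, whose carbonyl carbon (future C1) is attacked by the nucleophilic alkyl-bearing alkyne carbon C6 of 14 while the oxygen-bearing carbon C5 bonds to the former diazo carbon C4, a regiospecific [2+2] cycloaddition that closes the strained four-membered ring of 20. Strain release drives the 4π electrocyclic opening of 20 (cleavage of C1–C4) to dienylketene 21, and a 6π electrocyclic closure joins C1 to the methoxy-bearing terminus C2, closing the six-membered ring as dienone 22, which tautomerises to phenol 23. This is the diazoketone variant of the Danheiser benzannulation, a known reaction of oxygen- and nitrogen-substituted alkynes. The two transient sp3 centres (C4 in 20, C2 in 22) are erased by ring opening and enolisation, so no stereocontrol is needed. The selectivity required is the orientation of the alkyne, which is secured by the polarisation that the aryloxy oxygen imposes on the triple bond, and the reversible opening of 20 funnels the material into the one ketene geometry that can cyclise.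

Step 11
Reactants: 23 macrocyclic guaiacol-type phenol
Product: 24 O-MOM-protected macrocyclic methoxyquinone
Conditions: (KSO3)2NO, KH2PO4, acetone/H2O, rt
Reagents that add atoms: potassium nitrosodisulfonate, [K+].[K+].[O]N(S(=O)(=O)[O-])S(=O)(=O)[O-]
Why: Teuber oxidation, in which the phenoxyl radical of the 2,6-disubstituted phenol is trapped by a second nitroxide at the only open position, para carbon C4, and loss of the imidodisulfonate gives the 1,4-quinone, no other free phenol being present.

Step 12
Reactants: 24 O-MOM-protected macrocyclic methoxyquinone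
Product: 25 CNP0332646.0 (target)
Conditions: CF3CO2H, CH2Cl2, 0 °C to rt; aqueous work-up
Reagents that add atoms: none
Why: Acid-catalysed acetal cleavage in a non-nucleophilic medium frees the ring C phenol without addition–elimination at the vinylogous ester positions C2 and C5 of the quinone.

Compound list
1 | 3-bromo-4-hydroxybenzaldehyde | O=Cc1ccc(O)c(Br)c1 | starting material
2 | 3-bromo-4-(methoxymethoxy)benzaldehyde | COCOc1ccc(C=O)cc1Br | intermediate
3 | [3-(benzyloxy)phenyl]methanol | OCc1cccc(OCc2ccccc2)c1 | starting material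
4 | [3-(benzyloxy)benzyl]triphenylphosphonium bromide | [Br-].c1ccc(COc2cccc(C[P+](c3ccccc3)(c3ccccc3)c3ccccc3)c2)cc1 | intermediate
5 | [3-(benzyloxy)benzylidene]triphenylphosphorane (ylide, not isolated) | c1ccc(COc2cccc(C=P(c3ccccc3)(c3ccccc3)c3ccccc3)c2)cc1 | intermediate
6 | 3'-(benzyloxy)-3-bromo-4-(methoxymethoxy)stilbene (E/Z mixture) | COCOc1ccc(C=Cc2cccc(OCc3ccccc3)c2)cc1Br | intermediate
7 | methyl 3-(4-hydroxyphenyl)propanoate | COC(=O)CCc1ccc(O)cc1 | starting material
8 | methyl 3-(4-{5-[3-(benzyloxy)styryl]-2-(methoxymethoxy)phenoxy}phenyl)propanoate (E/Z mixture) | COC(=O)CCc1ccc(Oc2cc(C=Cc3cccc(OCc4ccccc4)c3)ccc2OCOC)cc1 | intermediate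
9 | methyl 3-(4-{5-[2-(3-hydroxyphenyl)ethyl]-2-(methoxymethoxy)phenoxy}phenyl)propanoate | COC(=O)CCc1ccc(Oc2cc(CCc3cccc(O)c3)ccc2OCOC)cc1 | intermediate
10 | 1-chloro-4-(4-{5-[2-(3-hydroxyphenyl)ethyl]-2-(methoxymethoxy)phenoxy}phenyl)butan-2-one | O=C(CCl)CCc1ccc(Oc2cc(CCc3cccc(O)c3)ccc2OCOC)cc1 | intermediate
11 | 18-membered macrocyclic α-aryloxy ketone: ring D–O–CH2–C(=O)–CH2CH2–ring B(1,4)–O–ring C (MOM ether ortho to that oxygen)–CH2CH2–ring D(1,3) | COCOc1ccc2CCc3cccc(OCC(=O)CCc4ccc(Oc1c2)cc4)c3 | intermediate
12 | lithium (Z)-enolate of 11 on the OCH2 side (not isolated) | [Li+].COCOc1ccc2CCc3cccc(O/C=C(\[O-])CCc4ccc(Oc1c2)cc4)c3 | intermediate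
13 | macrocyclic (Z)-enol triflate, ArO and OTf cis (not isolated) | COCOc1ccc2CCc3cccc(O/C=C(\OS(=O)(=O)C(F)(F)F)CCc4ccc(Oc1c2)cc4)c3 | intermediate
14 | 18-membered macrocyclic aryl ynol ether: ring D–O–C≡C–CH2CH2–ring B | COCOc1ccc2CCc3cccc(OC#CCCc4ccc(Oc1c2)cc4)c3 | intermediate
15 | (E)-4-methoxybut-3-en-2-one | CO/C=C/C(C)=O | starting material
16 | lithium dienolate of 15 (not isolated) | [Li+].CO/C=C/C(=C)[O-] | intermediate
17 | (E)-1,1,1-trifluoro-6-methoxyhex-5-ene-2,4-dione (not isolated) | CO/C=C/C(=O)CC(=O)C(F)(F)F | intermediate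
18 | (E)-1-diazo-4-methoxybut-3-en-2-one | CO/C=C/C(=O)C=[N+]=[N-] | intermediate
19 | (E)-4-methoxybuta-1,3-dien-1-one, vinylketene (not isolated) | CO/C=C/C=C=O | intermediate
20 | macrocycle-fused 3-aryloxy-2-alkyl-4-[(E)-2-methoxyvinyl]cyclobut-2-enone, racemic (not isolated) | CO/C=C/C1C(=O)C2=C1Oc3cccc(CCc4ccc(OCOC)c(Oc5ccc(CC2)cc5)c4)c3 | intermediate
21 | macrocyclic dienylketene, ketene and methoxyvinyl cis on the central alkene (not isolated) | CO/C=C/C=C1/Oc2cccc(CCc3ccc(OCOC)c(Oc4ccc(CCC1=C=O)cc4)c3)c2 | intermediate
22 | macrocyclic 6-methoxycyclohexa-2,4-dienone, racemic (not isolated) | COC1C=CC2=C(CCc3ccc(cc3)Oc3cc(ccc3OCOC)CCc3cccc(c3)O2)C1=O | intermediate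
23 | macrocyclic phenol: ring A with C1–OH, C2–OMe, C3–H, C4–H, C5–O–ring D, C6–CH2CH2–ring B | COc1ccc2Oc3cccc(CCc4ccc(OCOC)c(Oc5ccc(CCc2c1O)cc5)c4)c3 | intermediate
24 | O-MOM-protected macrocyclic methoxyquinone | COC1=CC(=O)C2=C(CCc3ccc(cc3)Oc3cc(ccc3OCOC)CCc3cccc(c3)O2)C1=O | intermediate
25 | CNP0332646.0 | COC1=CC(=O)C2=C(CCc3ccc(cc3)Oc3cc(ccc3O)CCc3cccc(c3)O2)C1=O | target

Total step count: 12. Longest linear sequence: 10 steps (1, 3, 4, 5, 6, 7, 8, 10, 11, 12).

Steps most likely to fail

Step 10. The aryloxy alkyne is less nucleophilic than an alkoxy alkyne. The ketene may therefore be lost to dimerisation before it is captured, and long irradiation may degrade the diaryl ether chromophores. The fallback sets out from 14 and makes the same ketene without light. Commercial (E)-4-methoxybut-2-enoic acid F1 is converted with (COCl)2 and catalytic DMF into (E)-4-methoxybut-2-enoyl chloride F2. F2 is added slowly to 14 and Et3N in toluene at 80–110 °C. The 1,4-dehydrochlorination gives vinylketene 19 at low stationary concentration, so the route is rejoined at 19 and runs through the same cascade to 23 in the same flask.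

Step 8. Deprotonation may occur on the CH2CH2 side of the ketone, which would lose regiocontrol in the triflation. The fallback sets out from 11. Soft enolisation with Me3SiOTf and Et3N in CH2Cl2 under equilibrating conditions should give the thermodynamic, oxygen-substituted macrocyclic (Z)-trimethylsilyl enol ether F3, which can be purified. MeLi in THF then cleaves the silyl group regiospecifically, and the route is rejoined at lithium enolate 12, which is triflated and eliminated as before.

Step 7. Intermolecular alkylation (oligomerisation) or base-induced self-condensation of the chloroketone may outrun ring closure. The fallback sets out from 9 and closes the ring at an sp2 carbon with copper as a template. Reduction with iBu2AlH at −78 °C gives 3-(4-{5-[2-(3-hydroxyphenyl)ethyl]-2-(methoxymethoxy)phenoxy}phenyl)propanal F4. Ramirez olefination (CBr4, PPh3) gives the gem-dibromoalkene F5. Intramolecular copper-catalysed vinylic C–O coupling (CuI, 2,2'-bipyridine, K3PO4, toluene, 110 °C, high dilution) gives the macrocyclic bromo enol ether F6. Dehydrobromination with KOtBu rejoins the route at 14 and bypasses 10 to 13.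

Further compounds
F1 | step 10 | (E)-4-methoxybut-2-enoic acid | COC/C=C/C(=O)O
F2 | step 10 | (E)-4-methoxybut-2-enoyl chloride | COC/C=C/C(=O)Cl
F3 | step 8 | macrocyclic (Z)-trimethylsilyl enol ether of 11 | COCOc1ccc2CCc3cccc(O/C=C(\O[Si](C)(C)C)CCc4ccc(Oc1c2)cc4)c3
F4 | step 7 | 3-(4-{5-[2-(3-hydroxyphenyl)ethyl]-2-(methoxymethoxy)phenoxy}phenyl)propanal | O=CCCc1ccc(Oc2cc(CCc3cccc(O)c3)ccc2OCOC)cc1
F5 | step 7 | 3-{2-[3-(4-(4,4-dibromobut-3-enyl)phenoxy)-4-(methoxymethoxy)phenyl]ethyl}phenol | BrC(Br)=CCCc1ccc(Oc2cc(CCc3cccc(O)c3)ccc2OCOC)cc1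
F6 | step 7 | macrocyclic 1-bromo enol ether (ring D–O–C(Br)=CH–CH2CH2–ring B) | COCOc1ccc2CCc3cccc(OC(Br)=CCCc4ccc(Oc1c2)cc4)c3
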